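The route rests on disconnecting the C2–C1′ σ bond at the centre of the cross-conjugated 2-carboxy-1,3-diene (C3=C2(CO2H)–C1′=C2′), the one bond flanked by two trigonal carbons whose alkene geometries can each be established in a separate fragment. A one-pot hydroboration/Suzuki–Miyaura coupling makes it: syn-hydroboration of the terminal alkyne of a citronellal-derived enyne sets the E C1′=C2′ alkene, and a Z-α-iodoenoate transfers its C2=C3 geometry with retention. The isopropylidene end of the enyne is a latent carboxyl (C7′), unmasked afterwards and C-acylated onto C3 of the (R)-6-methyl-dihydropyranone ring, which takes no part in the key step.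

Key step: step 4

Remark: locants C1–C6 refer to the hex-2-enoic acid, C1′–C7′ to the side chain counted from C2, and ring locants to the pyranone. The 3-acyl-4-hydroxy-pyranone is a tautomeric tricarbonyl and is drawn as the enol of the target.

Step 1
Reactants: 1 (S)-2-methylbutan-1-ol
Product: 2 (S)-2-methylbutanal
Conditions: TEMPO (1 mol %), KBr (10 mol %), NaOCl (1.1 equiv), NaHCO3, CH2Cl2/H2O, 0 °C
Reagents that add atoms: none
Why: TEMPO/hypochlorite (Anelli) oxidation through the oxoammonium salt stops at the aldehyde under buffered biphasic conditions, and the α-stereocentre, bought with 1, should not enolise at 0 °C in the short contact time.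

Step 2
Reactants: 2 (S)-2-methylbutanal
Product: 3 tert-butyl (S,Z)-2-iodo-4-methylhex-2-enoate
Conditions: Ph3P=CHCO2tBu, NIS, CH2Cl2, −20 °C; then K2CO3 and 2, −20 °C → rt
Reagents that add atoms: tert-butyl (triphenylphosphoranylidene)acetate, CC(C)(C)OC(=O)C=P(c1ccccc1)(c1ccccc1)c1ccccc1; N-iodosuccinimide, O=C1CCC(=O)N1I
Why: Wittig olefination with the α-iodo ylide made in situ by iodination of the stabilised ylide should place the sec-butyl group trans to the ester and therefore cis to iodine (Z), while the weakly basic ylide leaves the α-stereocentre of 2 intact.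

Step 3
Reactants: 4 (R)-citronellal
Product: 5 (R)-4,8-dimethylnon-7-en-1-yne
Conditions: dimethyl (1-diazo-2-oxopropyl)phosphonate, K2CO3, MeOH, 0 °C → rt
Reagents that add atoms: dimethyl (1-diazo-2-oxopropyl)phosphonate, COP(=O)(OC)C(=[N+]=[N-])C(C)=O
Why: Ohira–Bestmann (Seyferth–Gilbert) homologation turns the aldehyde into the terminal alkyne through a vinylidene carbene 1,2-hydride shift, and the stereocentre, bought with 4, is β to the carbonyl and cannot epimerise.

Step 4
Reactants: 5 (R)-4,8-dimethylnon-7-en-1-yne; 3 tert-butyl (S,Z)-2-iodo-4-methylhex-2-enoate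
Product: 7 tert-butyl (S,E)-2-[(R,E)-4,8-dimethylnona-1,7-dien-1-yl]-4-methylhex-2-enoate, via alkenylboronate 6 (not isolated)
Conditions: HBpin (1.1 equiv), Cp2Zr(H)Cl (5 mol %), Et3N (10 mol %), neat, 60 °C; then THF, aq K3PO4 (3 equiv), 3, Pd(OAc)2 (5 mol %), SPhos (10 mol %), 40 °C
Reagents that add atoms: none
Why: Cp2Zr(H)Cl adds Zr–H syn across the terminal C1′≡C2′ bond with the metal at the unhindered terminus and passes the alkenyl group to boron by σ-bond metathesis with HBpin, so 6 should form as the linear E alkenylboronate; zerovalent palladium (from Pd(OAc)2/SPhos) then inserts into the C2–I bond of 3 with retention, phosphate-assisted transmetalation delivers the alkenyl group, and reductive elimination closes the C2–C1′ σ bond. The closest known reaction type is the one-pot alkyne hydroboration/Suzuki–Miyaura alkenyl–alkenyl coupling used for stereodefined 1,3-dienes. No ring is closed and no stereocentre is created: the C4 and C4′ stereocentres are carried through untouched, and the two alkene geometries (C2=C3 from 3 by retention, C1′=C2′ from syn-hydroboration) follow from the stereospecificity of each elementary step. The step needs hydrometalation of the alkyne only, secured because the trisubstituted C7′=C8′ alkene is essentially inert to Cp2Zr(H)Cl/HBpin, and anti-Markovnikov regioselectivity, secured by the steric bias of a terminal alkyne. It also needs the coupling at the hindered, ester-bearing C2 to outrun protodeboronation of 6, for which the electron-rich biaryl phosphine and the reactive C–I bond are chosen; the tert-butyl ester should be inert to aqueous K3PO4.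

Step 5
Reactants: 7 tert-butyl (S,E)-2-[(R,E)-4,8-dimethylnona-1,7-dien-1-yl]-4-methylhex-2-enoate
Product: 9 (4R,6E,8E,10S)-8-(tert-butoxycarbonyl)-4,10-dimethyldodeca-6,8-dienoic acid, via aldehyde 8 (not isolated)
Conditions: O3, MeCN/H2O (9:1), 0 °C, Sudan Red 7B end point; N2 purge; then aq NaClO2 (3 equiv), 0 °C → rt
Reagents that add atoms: ozone, [O-][O+]=O; water, O; NaClO2 (sodium chlorite), [Na+].[O-]Cl=O
Why: Ozonolysis/Pinnick oxidation in one pot: electrophilic ozone should attack the isolated, electron-rich trisubstituted C7′=C8′ bond much faster than the ester-deactivated diene, water traps the carbonyl oxide so that aldehyde 8 forms without a reductive work-up, and NaClO2 then oxidises it to the acid with the co-formed hydrogen peroxide as hypochlorite scavenger.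

Step 6
Reactants: 10 methyl (R)-3-hydroxybutanoate
Product: 11 tert-butyl (R)-5-hydroxy-3-oxohexanoate
Conditions: tert-butyl acetate, LiN(iPr)2 (3.3 equiv each), THF, −78 °C; then 10, −78 → −30 °C; aq NH4Cl
Reagents that add atoms: tert-butyl acetate, CC(=O)OC(C)(C)C
Why: Crossed Claisen condensation in which excess lithium enolate first deprotonates the free hydroxyl and then acylates at the methyl ester, the β-keto ester being protected in situ as its enolate, so the carbinol stereocentre, bought with 10, is not touched.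

Step 7
Reactants: 11 tert-butyl (R)-5-hydroxy-3-oxohexanoate
Product: 13 (R)-4-hydroxy-6-methyl-5,6-dihydro-2H-pyran-2-one, via hydroxy keto acid 12 (not isolated)
Conditions: TFA, CH2Cl2, 0 °C → rt
Reagents that add atoms: none
Why: Acidolysis of the tert-butyl ester (loss of 2-methylpropene) followed by acid-catalysed 6-exo-trig lactonisation of the δ-hydroxy acid, which should outrun decarboxylation of the β-keto acid and gives the enolised pyrandione with the stereocentre unchanged.

Step 8
Reactants: 9 (4R,6E,8E,10S)-8-(tert-butoxycarbonyl)-4,10-dimethyldodeca-6,8-dienoic acid; 13 (R)-4-hydroxy-6-methyl-5,6-dihydro-2H-pyran-2-one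
Product: 15 tert-butyl (S,E)-2-[(R,E)-7-[(R)-4-hydroxy-6-methyl-2-oxo-5,6-dihydro-2H-pyran-3-yl]-4-methyl-7-oxohept-1-en-1-yl]-4-methylhex-2-enoate, via enol ester 14 (not isolated)
Conditions: DCC (1.2 equiv), DMAP (1.0 equiv), CH2Cl2, 0 °C → rt
Reagents that add atoms: none
Why: Steglich-type acylation of the enol oxygen of 13 followed by DMAP-relayed 1,3 O→C acyl shift (Fries-type) to ring C3, driven by formation of the chelated tricarbonyl, a reaction type established for 4-hydroxy-5,6-dihydropyran-2-ones.

Step 9
Reactants: 15 tert-butyl (S,E)-2-[(R,E)-7-[(R)-4-hydroxy-6-methyl-2-oxo-5,6-dihydro-2H-pyran-3-yl]-4-methyl-7-oxohept-1-en-1-yl]-4-methylhex-2-enoate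
Product: 16 (S,E)-2-[(R,E)-7-[(R)-4-hydroxy-6-methyl-2-oxo-5,6-dihydro-2H-pyran-3-yl]-4-methyl-7-oxohept-1-en-1-yl]-4-methylhex-2-enoic acid
Conditions: TFA/CH2Cl2 (1:4), 0 °C → rt
Reagents that add atoms: none
Why: Acidolysis of the tert-butyl ester through the tert-butyl cation; the acyl-pyranone (a ring type that itself forms in TFA in step 7), the ester-deactivated diene and the three stereocentres should be inert under these conditions.

Compound list
1 | (S)-2-methylbutan-1-ol | CC[C@H](C)CO | starting material
2 | (S)-2-methylbutanal | CC[C@H](C)C=O | intermediate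
3 | tert-butyl (S,Z)-2-iodo-4-methylhex-2-enoate | CC[C@H](C)/C=C(\I)C(=O)OC(C)(C)C | intermediate
4 | (R)-citronellal, (R)-3,7-dimethyloct-6-enal | C[C@H](CCC=C(C)C)CC=O | starting material
5 | (R)-4,8-dimethylnon-7-en-1-yne | C[C@H](CCC=C(C)C)CC#C | intermediate
6 | 2-[(R,E)-4,8-dimethylnona-1,7-dien-1-yl]-4,4,5,5-tetramethyl-1,3,2-dioxaborolane (formed in the flask) | C[C@H](CCC=C(C)C)C/C=C/B1OC(C)(C)C(C)(C)O1 | intermediate
7 | tert-butyl (S,E)-2-[(R,E)-4,8-dimethylnona-1,7-dien-1-yl]-4-methylhex-2-enoate | CC[C@H](C)/C=C(\C=C\C[C@H](C)CCC=C(C)C)C(=O)OC(C)(C)C | intermediate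
8 | tert-butyl (S,E)-4-methyl-2-[(R,E)-4-methyl-7-oxohept-1-en-1-yl]hex-2-enoate (formed in the flask) | CC[C@H](C)/C=C(\C=C\C[C@H](C)CCC=O)C(=O)OC(C)(C)C | intermediate
9 | (4R,6E,8E,10S)-8-(tert-butoxycarbonyl)-4,10-dimethyldodeca-6,8-dienoic acid | CC[C@H](C)/C=C(\C=C\C[C@H](C)CCC(=O)O)C(=O)OC(C)(C)C | intermediate
10 | methyl (R)-3-hydroxybutanoate | C[C@@H](O)CC(=O)OC | starting material
11 | tert-butyl (R)-5-hydroxy-3-oxohexanoate | C[C@@H](O)CC(=O)CC(=O)OC(C)(C)C | intermediate
12 | (R)-5-hydroxy-3-oxohexanoic acid (formed in the flask) | C[C@@H](O)CC(=O)CC(=O)O | intermediate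
13 | (R)-4-hydroxy-6-methyl-5,6-dihydro-2H-pyran-2-one (enol of (R)-6-methyldihydro-2H-pyran-2,4(3H)-dione) | C[C@@H]1CC(O)=CC(=O)O1 | intermediate
14 | (R)-6-methyl-2-oxo-5,6-dihydro-2H-pyran-4-yl (4R,6E,8E,10S)-8-(tert-butoxycarbonyl)-4,10-dimethyldodeca-6,8-dienoate (formed in the flask) | CC[C@H](C)/C=C(\C=C\C[C@H](C)CCC(=O)OC1=CC(=O)O[C@H](C)C1)C(=O)OC(C)(C)C | intermediate
15 | tert-butyl (S,E)-2-[(R,E)-7-[(R)-4-hydroxy-6-methyl-2-oxo-5,6-dihydro-2H-pyran-3-yl]-4-methyl-7-oxohept-1-en-1-yl]-4-methylhex-2-enoate | CC[C@H](C)/C=C(\C=C\C[C@H](C)CCC(=O)C1=C(O)C[C@@H](C)OC1=O)C(=O)OC(C)(C)C | intermediate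
16 | (S,E)-2-[(R,E)-7-[(R)-4-hydroxy-6-methyl-2-oxo-5,6-dihydro-2H-pyran-3-yl]-4-methyl-7-oxohept-1-en-1-yl]-4-methylhex-2-enoic acid | CC[C@H](C)/C=C(\C=C\C[C@H](C)CCC(=O)C1=C(O)C[C@@H](C)OC1=O)C(=O)O | target

Total step count: 9
Longest linear sequence: 6 steps (steps 1, 2, 4, 5, 8, 9)

Steps most likely to fail

Step 4 (key step). Transmetalation of the pinacol boronate to the hindered, ester-bearing alkenylpalladium iodide may be slow, so that protodeboronation of 6 and reductive loss of iodine from 3 take over. The fallback moves to a base-free Negishi coupling and sets out from 5. Stoichiometric Cp2Zr(H)Cl in THF at rt should give chlorobis(cyclopentadienyl)[(R,E)-4,8-dimethylnona-1,7-dien-1-yl]zirconium F1. ZnCl2 transmetalates it to [(R,E)-4,8-dimethylnona-1,7-dien-1-yl]zinc chloride F2, and Pd(PPh3)4 couples this with 3 at rt. The fallback comes back to the route at 7.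

Step 5. Ozone may not discriminate sharply enough and may also cleave the C1′=C2′ or C2=C3 bond of the diene, or chlorine species may attack the diene during the chlorite oxidation. The fallback cleaves before coupling and sets out from 5. Ozonolysis in CH2Cl2/methanolic NaOH at −78 °C should convert the isopropylidene end directly into methyl (R)-4-methylhept-6-ynoate F3, the terminal alkyne reacting far more slowly with ozone. The hydroboration of step 4 then gives methyl (R,E)-4-methyl-7-(4,4,5,5-tetramethyl-1,3,2-dioxaborolan-2-yl)hept-6-enoate F4. Suzuki–Miyaura coupling with 3 gives tert-butyl (S,E)-2-[(R,E)-7-methoxy-4-methyl-7-oxohept-1-en-1-yl]-4-methylhex-2-enoate F5. LiOH in THF/H2O at 0 °C should saponify only the unhindered methyl ester, and the fallback comes back to the route at 9.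

Step 2. Iodination of the ylide may be incomplete, the Z/E ratio may erode in the olefination, or 2 may epimerise during a long reaction with the sluggish iodo ylide. The fallback introduces the halogen after the olefination and sets out from 2. A salt-free Wittig reaction with Ph3P=CHCO2tBu gives tert-butyl (S,E)-4-methylhex-2-enoate F6. Br2 in CH2Cl2 at 0 °C adds anti to give tert-butyl (2R,3S,4S)-2,3-dibromo-4-methylhexanoate F7 and tert-butyl (2S,3R,4S)-2,3-dibromo-4-methylhexanoate F8. Et3N then removes HBr by an E1cB path under thermodynamic control to give tert-butyl (S,Z)-2-bromo-4-methylhex-2-enoate F9. This bromide takes the place of 3 in step 4, and the fallback comes back to the route at 7.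

Further compounds
F1 | step 4 | chlorobis(cyclopentadienyl)[(R,E)-4,8-dimethylnona-1,7-dien-1-yl]zirconium | C[C@H](CCC=C(C)C)C/C=C/[Zr](Cl)(C1C=CC=C1)C1C=CC=C1
F2 | step 4 | [(R,E)-4,8-dimethylnona-1,7-dien-1-yl]zinc chloride | C[C@H](CCC=C(C)C)C/C=C/[Zn]Cl
F3 | step 5 | methyl (R)-4-methylhept-6-ynoate | C[C@H](CCC(=O)OC)CC#C
F4 | step 5 | methyl (R,E)-4-methyl-7-(4,4,5,5-tetramethyl-1,3,2-dioxaborolan-2-yl)hept-6-enoate | C[C@H](CCC(=O)OC)C/C=C/B1OC(C)(C)C(C)(C)O1
F5 | step 5 | tert-butyl (S,E)-2-[(R,E)-7-methoxy-4-methyl-7-oxohept-1-en-1-yl]-4-methylhex-2-enoate | CC[C@H](C)/C=C(\C=C\C[C@H](C)CCC(=O)OC)C(=O)OC(C)(C)C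
F6 | step 2 | tert-butyl (S,E)-4-methylhex-2-enoate | CC[C@H](C)/C=C/C(=O)OC(C)(C)C
F7 | step 2 | tert-butyl (2R,3S,4S)-2,3-dibromo-4-methylhexanoate | CC[C@H](C)[C@H](Br)[C@H](Br)C(=O)OC(C)(C)C
F8 | step 2 | tert-butyl (2S,3R,4S)-2,3-dibromo-4-methylhexanoate | CC[C@H](C)[C@@H](Br)[C@@H](Br)C(=O)OC(C)(C)C
F9 | step 2 | tert-butyl (S,Z)-2-bromo-4-methylhex-2-enoate | CC[C@H](C)/C=C(\Br)C(=O)OC(C)(C)C
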